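## The problem

Target **35** is a labdane. Its trans-fused decalin (rings A and B) carries a tetrasubstituted C8=C9 alkene, a 7α-acetoxy group, a free 6β-hydroxyl and, on C9, a five-carbon chain that ends in a (Z)-trisubstituted allylic acetate. Four contiguous stereocentres (C5, C6, C7, C10) have to be set. C10 is quaternary and lies between C5 (itself next to the quaternary C4) and the alkene carbon C9, so a plain enolate methylation at the ring fusion is not an attractive way to make it.

The centres can be made to control one another in a chain. A carbinol centre at C6 is adjacent to C5 and 1,3 to C20, so it can direct both ring-fusion centres. Once the trans-decalin exists, C20 and the 4β-methyl group shield the β face, so C6 can be re-set by α-face hydride attack. The 6β-hydroxyl can then deliver hydride to C7 and fix the trans-diol.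

The two allylic acetates are fragile: the primary one on the Z alkene can ionise and isomerise, and the secondary one next to the tetrasubstituted alkene can eliminate or migrate. Late steps must therefore avoid strong acid, strong base and dissolving metal, and the esters should come last. The three hydroxyls can be told apart without protecting groups, because the 6β-hydroxyl is syn-axial to both C20 and the 4β-methyl group.

The feature that opens the route is the position of C20. It sits on C10, next to C5–H and 1,3 to O6. A C5=C10 alkene bearing a 6β-hydroxyl can therefore accept a methylene unit from a zinc carbenoid held on that oxygen. The extra C5–C20 bond, which the target does not contain, then lies α to a C6 carbonyl and can be cut by electron transfer.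

## Retrosynthesis

**35 to 34.** The two acyl–oxygen bonds at O7 and O15 are cut last. Carrying acetates through organometallic and hydride steps is not possible, and triol **34** offers three hydroxyls of very different accessibility. The forward step must acetylate the primary and the secondary allylic hydroxyl and leave the hindered 6β-hydroxyl.

**34 to 33 to 32.** The C7–H bond is cut (carbinol back to ketone), then the two O–Si bonds. A ketone at C7 removes one stereocentre and lets C6 control C7 through intramolecular hydride delivery. The neighbouring option, capturing a C7–C9 allyl cation with acetate, would give the ester directly, but it invites elimination to dienes and interference by the C6 oxygen. The forward reduction needs a free 6β-hydroxyl, hence desilylation of **32** to **33** first.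

**32 to 31 to 21 + 28.** The C7 carbonyl and the C8=C9 alkene are traced to a tertiary C9 carbinol with a C7=C8 alkene (**31**), and then the C9–C11 bond is cut. This cut separates the decalin from the side chain at the only point where a carbonyl (C9 of enone **21**) is available, and the transposition then delivers the C7 oxygen. A cross-coupling at a C9 enol triflate would make the alkene but not the C7 oxygen. The forward steps ask for 1,2-addition to a hindered enone and an oxidative [3,3] shift.

**28 to 27 to 26 to 24 to 22.** The side chain is cut at C13–C16 (methyl) and C14–C15 (ester carbon). A syn carbocupration of ynoate **24** fixes the Z geometry in one step. Olefination of a methyl ketone, the neighbouring cut at C13=C14, gives poor Z control. The forward sequence must protonate the alkenylcopper species **25** cold and must not let the C15 oxygen displace the C11 bromide.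

**21 to 19 to 17 to 16.** The C7=C8 bond (dehydrogenation), the C8–C17 bond (enolate methylation) and the O–Si bond are cut. Because C10 is quaternary, the C9 ketone of **17** can enolise in one direction only, so both steps are regiospecific. Ketone **16** has no carbon missing from ring B except C17.

**16 to 14 to 12.** The C6 carbinol is traced to ketone **14** and the C9 carbonyl to its dimethyl ketal. Then the C5–C20 bond is re-formed retrosynthetically to give cyclopropyl ketone **12**. This reconnection turns the quaternary methyl problem into a cyclopropane problem and ties C10 to C5. The forward cleavage must break C5–C20 and not C5–C10, and the enolate **13** must protonate to the trans-decalone.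

**12 to 11 to 9 (key).** The C10–C20 and C5–C20 bonds are cut together. Allylic alcohol **9** has a single stereocentre. The forward step must add methylene to a tetrasubstituted alkene on the face of the hydroxyl without disturbing the allylic ketal.

**9 to 8 to 7.** The C6–H bond (enantioselective ketone reduction) and the C7–H/C8–H bonds (hydrogenation) are cut. Quinone monoketal **7** is achiral; the whole absolute configuration then rests on one catalytic reduction.

**7 to 6 to 5.** The ketal C–O bonds are cut back to the 1,4-dimethoxyarene **5**. The arene supplies ring B with oxygen at exactly C6 and C9. The forward monohydrolysis must choose the C6 ketal.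

**5 to 4 to 1 + 2.** The C4–C5 bond (Friedel–Crafts) and the C1–C10 bond (aryl alkylation) are cut. The homoprenyl unit **2** brings C1–C4 and the gem-dimethyl group, and the symmetry of **1** removes any regiochemical question.

## Roads not taken

Alternative 1: The cut goes through ring A at C1–C2 and C5–C10, and later through ring B at an aldol bond. In the forward sense a chiral cationic boron Lewis acid would catalyse the Diels–Alder reaction of 2-methylacrolein A1 with the (E)-silyloxymethyl diene A2 to give the ring A aldehyde A3. C10 (methyl and formyl) and C5 (hydrogen and silyloxymethyl) are set in that one event, and the exo preference of α-substituted enals gives the right relative configuration. No temporary bond has to be made and broken. The weak points lie after the key step. A3 carries only one methyl on C4, as an alkene carbon, so the gem-dimethyl group still needs a C–C bond next to C5. A3 also lacks C7, C8, C17, both ring B oxygens and the side chain, so a long linear sequence follows, and the aldol closure must still produce the tetrasubstituted alkene beside a 6β,7α-diol. In setting C5 and C10 this road is more direct than the chosen plan, which spends steps 6 to 10 on it. The chosen plan sets against this that ring B with oxygen at C6 and C9 and the gem-dimethyl group are in place four steps from an arene.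

Alternative 2: The cut removes C5–C10 and C6–C7 at once. Forward, an acyclic (E)-nitroalkene tethered to a tetrasubstituted diene would undergo thermal intramolecular Diels–Alder reaction to the nitro labdadiene A4. Both rings, three stereocentres and the C8=C9 alkene form together, with the side chain and its acetate already in place; no other plan gains as much in one step. For this target the difficulties are several. The C5–C10 bond joins a carbon next to the quaternary C4 to a fully substituted diene terminus, so high temperature would be needed while a Z-allylic acetate and a nitroalkene are present. The ring fusion and absolute configuration depend on a C3 ether that the target lacks and that must be removed afterwards. A4 has C7 as a methylene and C6 as an α-nitro carbon, so conversion to a ketone, reduction to the 6β-alcohol and a separate C7 oxidation remain. The geometrically defined tetrasubstituted diene is itself hard to make. If the cycloaddition worked, the bicycle would be reached in fewer steps than on the chosen line to **21**. The chosen plan sets against this precedent for each bond formed at the hindered centres and a C6 oxygen that is present from the start and used twice for stereocontrol.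

Alternative 3: The cut is the C8=C9 bond. Forward, ring-closing metathesis of two 1,1-disubstituted alkenes on a preformed ring A would give the protected triol A5. The merits are real: A5 is two or three operations from **35**, the side chain is in place, C6 and C7 can be set by acyclic stereocontrol, and no redox work on ring B follows. This endgame is clearly shorter than steps 18 to 22 here. The weak point is the ring closure itself. Metathesis to tetrasubstituted cyclohexenes is reliable for unhindered dienes with sterically reduced carbene ligands. Here one alkene sits on the quaternary C10 and the other next to the oxygenated C7, with a free hydroxyl and a further trisubstituted alkene present. Ring A with C5 and the quaternary C10 must also be made enantioselectively beforehand, so the central stereochemical problem is moved and not solved. Acidic removal of the C7 methoxymethyl ether beside a tetrasubstituted allylic system is a further concern. The chosen plan offers less convergence, but its ring closure (Friedel–Crafts onto an arene) is sterically undemanding and its key step creates the quaternary centre itself.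

Key step: step 7

Assumption: ring and chain carbons carry labdane numbers (C18/C19 on C4, C20 on C10, C17 on C8, C16 on C13; β is the face of C20); the C8 epimers of **19** and the C9 epimers of **31** are carried as mixtures because both centres become trigonal later.

Step 1
Reactants: 1 1,4-dimethoxybenzene; 2 5-bromo-2-methylpent-2-ene
Product: 4 1,4-dimethoxy-2-(4-methylpent-3-en-1-yl)benzene, via 2,5-dimethoxyphenyllithium 3 (not isolated)
Conditions: n-BuLi, TMEDA, THF, 0 °C; then 2, −78 °C → rt
Reagents that add atoms: none
Why: Directed ortho-lithiation of 1 gives 3, which is alkylated by the primary bromide 2 in an SN2 reaction; the two methoxy groups are equivalent, so only one regioisomer can form.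

Step 2
Reactants: 4 1,4-dimethoxy-2-(4-methylpent-3-en-1-yl)benzene
Product: 5 5,8-dimethoxy-1,1-dimethyl-1,2,3,4-tetrahydronaphthalene
Conditions: MeSO3H, CH2Cl2, 0 °C → rt
Reagents that add atoms: none
Why: Intramolecular Friedel–Crafts cycloalkylation: protonation of the trisubstituted alkene gives a tertiary cation that attacks the only free ortho position, activated by the adjacent methoxy group, and closes the six-membered ring with the gem-dimethyl carbon C4 on C5.

Step 3
Reactants: 5 5,8-dimethoxy-1,1-dimethyl-1,2,3,4-tetrahydronaphthalene
Product: 6 5,5,8,8-tetramethoxy-1,1-dimethyl-1,2,3,4,5,8-hexahydronaphthalene (quinone bisketal)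
Conditions: Pt anode, constant current, KOH (1%), MeOH, 0 °C, undivided cell
Reagents that add atoms: methanol, CO
Why: Anodic oxidation of 1,4-dimethoxyarenes in basic methanol is the standard entry to quinone bisketals; two electrons are removed and methoxide is captured at both ipso carbons.

Step 4
Reactants: 6 quinone bisketal
Product: 7 4,4-dimethoxy-8,8-dimethyl-5,6,7,8-tetrahydronaphthalen-1(4H)-one (quinone monoketal; C6 carbonyl, C9 ketal)
Conditions: AcOH/H2O (8%), acetone, 0 °C → rt
Reagents that add atoms: water, O
Why: Acid-catalysed monohydrolysis of a quinone bisketal stops at the monoketal because the dienone deactivates the second ketal; the ketal beside C5 should ionise first, since loss of methanol relieves the strain between its methoxy groups and the C4 gem-dimethyl group and the cation is stabilised at C10 by the C1 methylene.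

Step 5
Reactants: 7 quinone monoketal
Product: 8 4,4-dimethoxy-8,8-dimethyl-3,4,5,6,7,8-hexahydronaphthalen-1(2H)-one
Conditions: H2 (1 atm), RhCl(PPh3)3 (cat.), benzene, rt
Reagents that add atoms: none
Why: Homogeneous hydrogenation with RhCl(PPh3)3 reduces the cis-disubstituted C7=C8 bond and leaves the tetrasubstituted C5=C10 bond, without the hydrogenolysis and aromatisation that heterogeneous catalysts can cause with quinone monoketals.

Step 6
Reactants: 8 enone ketal
Product: 9 (R)-4,4-dimethoxy-8,8-dimethyl-1,2,3,4,5,6,7,8-octahydronaphthalen-1-ol (labdane numbering: 9,9-dimethoxy-4,4-dimethyl-Δ5(10)-octalin-6β-ol)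
Conditions: (S)-1-methyl-3,3-diphenyltetrahydro-1H,3H-pyrrolo[1,2-c][1,3,2]oxazaborole (0.1 equiv), BH3·SMe2, THF, −20 °C; MeOH quench, NaHCO3 work-up
Reagents that add atoms: none
Why: Corey–Bakshi–Shibata reduction; the ketone binds the catalyst with the fully substituted alkenyl carbon C5 as the large group and C7H2 as the small one, so the (S)-catalyst should deliver hydride to give the (R)-carbinol (6β-OH), the only stereocentre of 9.

Step 7
Reactants: 9 (R)-allylic alcohol
Product: 11 (5R,6R,10R)-9,9-dimethoxy-4,4-dimethyl-5β,10β-methanodecalin-6β-ol (cyclopropane C5–C20–C10 on the face of the hydroxyl), via iodomethylzinc alkoxide 10 (not isolated)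
Conditions: Et2Zn (3 equiv), CH2I2 (6 equiv), CH2Cl2, −10 → 0 °C; NaHCO3 work-up
Reagents that add atoms: diiodomethane, ICI
Why: Et2Zn deprotonates the C6 hydroxyl and with CH2I2 forms the iodomethylzinc alkoxide 10, in which the carbenoid carbon is held over the β face of the C5=C10 alkene. Methylene is then transferred in one concerted step through a butterfly transition state to both alkene carbons, so the three-membered ring closes by a (2+1) addition that forms C10–C20 and the temporary C5–C20 bond. The closest known reaction type is the hydroxyl-directed Simmons–Smith cyclopropanation in its Furukawa form, which is established for cyclic allylic alcohols with ring-fusion tetrasubstituted alkenes and is tolerated by ketals of cyclic enones. Both new stereocentres, C5 and C10, are controlled by the C6 carbinol centre, because the methylene enters syn to the oxygen and gives the 5β,10β bridge. The step needs facial selectivity and survival of the allylic dimethyl ketal. A(1,2) strain against the C4 gem-dimethyl group holds the C6–O bond pseudoaxial, so it points along the alkene face, and the zinc alkoxide binds the carbenoid far more firmly than the ketal oxygens can. The alkene is electron-rich and the only one present, and excess reagent in a non-coordinating solvent should offset the shielding by C4 and C9.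

Step 8
Reactants: 11 cyclopropyl carbinol
Product: 12 (5R,10R)-9,9-dimethoxy-4,4-dimethyl-5β,10β-methanodecalin-6-one
Conditions: 1,1,1-triacetoxy-1,1-dihydro-1,2-benziodoxol-3(1H)-one (DMP), NaHCO3, CH2Cl2, 0 °C → rt
Reagents that add atoms: none
Why: Buffered periodinane oxidation converts the hindered secondary carbinol to the ketone without ionising the cyclopropylcarbinyl system or the ketal; C5 and C10 are not touched.

Step 9
Reactants: 12 cyclopropyl ketone
Product: 14 (5S,10S)-9,9-dimethoxy-4,4,10-trimethyl-trans-decalin-6-one (5α-H, 10β-methyl), via lithium enolate 13 (not isolated)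
Conditions: Li (2.5 equiv), NH3 (l), THF, −78 °C; then NH4Cl
Reagents that add atoms: none
Why: Dissolving-metal reduction of a conjugated cyclopropyl ketone: the ketyl cleaves the cyclopropane bond that overlaps best with the carbonyl π system, the exocyclic C5–C20 bond, whereas C5–C10 lies near the carbonyl plane and stays. C20 thus becomes the 10β-methyl group, and enolate 13 is protonated at C5 on quench to the more stable trans-fused decalone.

Step 10
Reactants: 14 trans-decalone ketal
Product: 16 (5S,6R,10S)-6β-hydroxy-4,4,10-trimethyl-trans-decalin-9-one, via 6β-hydroxy ketal 15 (not isolated)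
Conditions: LiAlH4, Et2O, 0 °C; then 1 M HCl, THF, rt
Reagents that add atoms: water, O
Why: Hydride attacks the C6 carbonyl from the α face because the β face is blocked by the syn-axial C20 and 4β-methyl groups, giving the axial 6β-alcohol 15; the dimethyl ketal is then hydrolysed during the acidic work-up.

Step 11
Reactants: 16 hydroxy ketone
Product: 17 (5S,6R,10S)-6β-(triethylsilyloxy)-4,4,10-trimethyl-trans-decalin-9-one
Conditions: TESOTf, 2,6-lutidine, CH2Cl2, −78 → 0 °C
Reagents that add atoms: triethylsilyl trifluoromethanesulfonate, CC[Si](CC)(CC)OS(=O)(=O)C(F)(F)F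
Why: Silylation with a silyl triflate and 2,6-lutidine is the standard way to protect hindered axial alcohols; the triethylsilyl group is small enough to enter between the two syn-axial methyl groups and is removed later with fluoride.

Step 12
Reactants: 17 silyloxy ketone
Product: 19 6β-(triethylsilyloxy)-4,4,8,10-tetramethyl-trans-decalin-9-one (mixture of C8 epimers), via lithium enolate 18 (not isolated)
Conditions: LiN(i-Pr)2, THF, −78 °C; then MeI, −78 → −20 °C
Reagents that add atoms: iodomethane, CI
Why: C10 is quaternary, so only the C8–C9 enolate 18 can form, and it is C-methylated by MeI; the C8 configuration is not controlled and is erased in step 13.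

Step 13
Reactants: 19 α-methyl ketone
Product: 21 (5S,6R,10S)-6β-(triethylsilyloxy)-4,4,8,10-tetramethyl-Δ7-octalin-9-one (C7=C8 enone), via trimethylsilyl enol ether 20 (not isolated)
Conditions: TMSOTf, Et3N, CH2Cl2, 0 °C; then Pd(OAc)2 (1.1 equiv), MeCN, rt
Reagents that add atoms: none
Why: Saegusa–Ito oxidation: soft enolisation gives the only possible silyl enol ether 20, and Pd(OAc)2 forms the palladium enolate, which undergoes β-hydride elimination towards the ring methylene C7 to give the endocyclic 2-methyl enone, as other 2-methylcycloalkanone silyl enol ethers do.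

Step 14
Reactants: 22 4-bromobut-1-yne
Product: 24 methyl 5-bromopent-2-ynoate, via lithium acetylide 23 (not isolated)
Conditions: n-BuLi, THF, −78 °C; then ClCO2Me, −78 → 0 °C
Reagents that add atoms: methyl chloroformate, COC(=O)Cl
Why: The terminal alkyne C–H is the most acidic site, and the lithium acetylide 23 is acylated by the chloroformate at low temperature, where the primary bromide is inert.

Step 15
Reactants: 24 methyl 5-bromopent-2-ynoate
Product: 26 methyl (Z)-5-bromo-3-methylpent-2-enoate, via alkenylcuprate 25 (not isolated)
Conditions: Me2CuLi (from MeLi, CuI), THF, −78 °C; then MeOH, −78 °C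
Reagents that add atoms: lithium dimethylcuprate, [Li+].C[Cu-]C
Why: Conjugate addition of a lithium dialkylcuprate to an ynoate is a syn carbocupration at −78 °C; protonation of the configurationally stable alkenylcuprate 25 with retention places the new methyl cis to hydrogen, that is, the bromoethyl chain cis to the ester (Z).

Step 16
Reactants: 26 (Z)-enoate
Product: 27 (Z)-5-bromo-3-methylpent-2-en-1-ol
Conditions: i-Bu2AlH (2.2 equiv), CH2Cl2, −78 °C
Reagents that add atoms: none
Why: i-Bu2AlH reduces the conjugated ester to the allylic alcohol by 1,2-addition at low temperature without changing the alkene geometry or touching the primary bromide.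

Step 17
Reactants: 27 (Z)-bromo alcohol
Product: 28 (Z)-[(5-bromo-3-methylpent-2-en-1-yl)oxy](tert-butyl)dimethylsilane
Conditions: TBSOTf, 2,6-lutidine, CH2Cl2, −78 °C
Reagents that add atoms: tert-butyldimethylsilyl trifluoromethanesulfonate, CC(C)(C)[Si](C)(C)OS(=O)(=O)C(F)(F)F
Why: Silylation with the triflate and a non-nucleophilic base is fast at −78 °C, so the allylic hydroxyl is protected before it can displace the cis-disposed primary bromide.

Step 18
Reactants: 28 (Z)-bromide; 21 enone
Product: 31 6β-(triethylsilyloxy)-15-(tert-butyldimethylsilyloxy)labda-7,13(Z)-dien-9-ol (mixture of C9 epimers), via Grignard reagent 29 (not isolated), via organocerium reagent 30 (not isolated)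
Conditions: 28, Mg, THF, rt; CeCl3, THF, −78 °C; then 21, −78 → 0 °C
Reagents that add atoms: none
Why: Organocerium reagents made from Grignard reagents and CeCl3 add 1,2 to hindered, enolisable enones of the 2,6,6-trisubstituted cyclohexenone type; the C9 configuration does not matter because C9 becomes trigonal in step 19.

Step 19
Reactants: 31 tertiary allylic alcohol
Product: 32 (5S,6S,10S)-6β-(triethylsilyloxy)-15-(tert-butyldimethylsilyloxy)labda-8,13(Z)-dien-7-one
Conditions: (C5H5NH)[CrO3Cl], NaOAc, 4 Å molecular sieves, CH2Cl2, rt
Reagents that add atoms: pyridinium chlorochromate, [O-][Cr](=O)(=O)Cl.c1cc[nH+]cc1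
Why: Babler–Dauben oxidative transposition: the tertiary allylic alcohol forms a chromate ester that undergoes a [3,3] shift to C7 and is then oxidised, giving the transposed enone with the tetrasubstituted C8=C9 alkene; NaOAc buffers the medium for the silyl ethers and the α-silyloxy ketone.

Step 20
Reactants: 32 bis-silyl enone
Product: 33 (5S,6S,10S)-6β,15-dihydroxylabda-8,13(Z)-dien-7-one
Conditions: HF·pyridine, pyridine, THF, 0 °C → rt
Reagents that add atoms: none
Why: Buffered HF·pyridine cleaves the primary tert-butyldimethylsilyl ether and the hindered triethylsilyl ether under mildly acidic conditions that should not enolise the α-hydroxy enone, so C6 keeps its configuration.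

Step 21
Reactants: 33 dihydroxy enone
Product: 34 (5S,6S,7S,10S)-labda-8,13(Z)-diene-6β,7α,15-triol
Conditions: Me4N[BH(OAc)3], MeCN/AcOH, −20 °C
Reagents that add atoms: none
Why: Hydroxyl-directed triacetoxyborohydride reduction: the C6 hydroxyl exchanges with an acetate on boron and hydride is delivered intramolecularly to the β face of the C7 carbonyl, which sets the 7α-hydroxyl trans to the 6β-hydroxyl; the reagent is too weak to reduce the hindered enone from outside.

Step 22
Reactants: 34 triol
Product: 35 (5S,6S,7S,10S)-6β-hydroxylabda-8,13(Z)-diene-7α,15-diyl diacetate (CNP0415913.2)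
Conditions: Ac2O (2.2 equiv), pyridine, CH2Cl2, 0 °C → rt
Reagents that add atoms: acetic anhydride, CC(=O)OC(C)=O
Why: The primary allylic C15 hydroxyl and the secondary allylic C7 hydroxyl are acetylated by Ac2O in pyridine, whereas the 6β-hydroxyl, syn-axial to C20 and the 4β-methyl group, should not react without an acyl-transfer catalyst; the trans-diaxial geometry also disfavours acyl migration from O7 to O6.

## Compound list

1 | 1,4-dimethoxybenzene | COc1ccc(OC)cc1 | starting material
2 | 5-bromo-2-methylpent-2-ene | CC(C)=CCCBr | starting material
3 | 2,5-dimethoxyphenyllithium | COc1ccc(OC)c([Li])c1 | intermediate (not isolated)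
4 | 1,4-dimethoxy-2-(4-methylpent-3-en-1-yl)benzene | COc1ccc(OC)c(CCC=C(C)C)c1 | intermediate
5 | 5,8-dimethoxy-1,1-dimethyl-1,2,3,4-tetrahydronaphthalene | COc1ccc(OC)c2c1CCCC2(C)C | intermediate
6 | 5,5,8,8-tetramethoxy-1,1-dimethyl-1,2,3,4,5,8-hexahydronaphthalene | COC1(OC)C=CC(OC)(OC)C2=C1C(C)(C)CCC2 | intermediate
7 | 4,4-dimethoxy-8,8-dimethyl-5,6,7,8-tetrahydronaphthalen-1(4H)-one | O=C1C=CC(OC)(OC)C2=C1C(C)(C)CCC2 | intermediate
8 | 4,4-dimethoxy-8,8-dimethyl-3,4,5,6,7,8-hexahydronaphthalen-1(2H)-one | O=C1CCC(OC)(OC)C2=C1C(C)(C)CCC2 | intermediate
9 | (R)-4,4-dimethoxy-8,8-dimethyl-1,2,3,4,5,6,7,8-octahydronaphthalen-1-ol | O[C@@H]1CCC(OC)(OC)C2=C1C(C)(C)CCC2 | intermediate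
10 | iodomethylzinc alkoxide of 9 | IC[Zn]O[C@@H]1CCC(OC)(OC)C2=C1C(C)(C)CCC2 | intermediate (not isolated)
11 | (5R,6R,10R)-9,9-dimethoxy-4,4-dimethyl-5β,10β-methanodecalin-6β-ol | O[C@@H]1CCC(OC)(OC)[C@]23C[C@]12C(C)(C)CCC3 | intermediate
12 | (5R,10R)-9,9-dimethoxy-4,4-dimethyl-5β,10β-methanodecalin-6-one | O=C1CCC(OC)(OC)[C@]23C[C@]12C(C)(C)CCC3 | intermediate
13 | lithium C5–C6 enolate of 14 | COC1(OC)CCC(O[Li])=C2C(C)(C)CCC[C@]12C | intermediate (not isolated)
14 | (5S,10S)-9,9-dimethoxy-4,4,10-trimethyl-trans-decalin-6-one | COC1(OC)CCC(=O)[C@H]2C(C)(C)CCC[C@]12C | intermediate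
15 | (5S,6R,10S)-9,9-dimethoxy-4,4,10-trimethyl-trans-decalin-6β-ol | COC1(OC)CC[C@@H](O)[C@H]2C(C)(C)CCC[C@]12C | intermediate (not isolated)
16 | (5S,6R,10S)-6β-hydroxy-4,4,10-trimethyl-trans-decalin-9-one | O=C1CC[C@@H](O)[C@H]2C(C)(C)CCC[C@]12C | intermediate
17 | (5S,6R,10S)-6β-(triethylsilyloxy)-4,4,10-trimethyl-trans-decalin-9-one | O=C1CC[C@@H](O[Si](CC)(CC)CC)[C@H]2C(C)(C)CCC[C@]12C | intermediate
18 | lithium C8–C9 enolate of 17 | [Li]OC1=CC[C@@H](O[Si](CC)(CC)CC)[C@H]2C(C)(C)CCC[C@]12C | intermediate (not isolated)
19 | 6β-(triethylsilyloxy)-4,4,8,10-tetramethyl-trans-decalin-9-one (C8 epimers) | O=C1C(C)C[C@@H](O[Si](CC)(CC)CC)[C@H]2C(C)(C)CCC[C@]12C | intermediate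
20 | 9-trimethylsilyl enol ether of 19 (C8=C9) | C[Si](C)(C)OC1=C(C)C[C@@H](O[Si](CC)(CC)CC)[C@H]2C(C)(C)CCC[C@]12C | intermediate (not isolated)
21 | (5S,6R,10S)-6β-(triethylsilyloxy)-4,4,8,10-tetramethyl-Δ7-octalin-9-one | O=C1C(C)=C[C@@H](O[Si](CC)(CC)CC)[C@H]2C(C)(C)CCC[C@]12C | intermediate
22 | 4-bromobut-1-yne | C#CCCBr | starting material
23 | (4-bromobut-1-ynyl)lithium | [Li]C#CCCBr | intermediate (not isolated)
24 | methyl 5-bromopent-2-ynoate | COC(=O)C#CCCBr | intermediate
25 | lithium (Z)-alkenyl(methyl)cuprate from 24 (copper at C14, cis to C16) | [Li+].COC(=O)/C([Cu-]C)=C(/C)CCBr | intermediate (not isolated)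
26 | methyl (Z)-5-bromo-3-methylpent-2-enoate | COC(=O)/C=C(/C)CCBr | intermediate
27 | (Z)-5-bromo-3-methylpent-2-en-1-ol | OC/C=C(/C)CCBr | intermediate
28 | (Z)-[(5-bromo-3-methylpent-2-en-1-yl)oxy](tert-butyl)dimethylsilane | CC(C)(C)[Si](C)(C)OC/C=C(/C)CCBr | intermediate
29 | Grignard reagent from 28 | CC(C)(C)[Si](C)(C)OC/C=C(/C)CC[Mg]Br | intermediate (not isolated)
30 | dichlorocerium reagent from 29 | CC(C)(C)[Si](C)(C)OC/C=C(/C)CC[Ce](Cl)Cl | intermediate (not isolated)
31 | 6β-(triethylsilyloxy)-15-(tert-butyldimethylsilyloxy)labda-7,13(Z)-dien-9-ol (C9 epimers) | CC(C)(C)[Si](C)(C)OC/C=C(/C)CCC1(O)C(C)=C[C@@H](O[Si](CC)(CC)CC)[C@H]2C(C)(C)CCC[C@]12C | intermediate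
32 | (5S,6S,10S)-6β-(triethylsilyloxy)-15-(tert-butyldimethylsilyloxy)labda-8,13(Z)-dien-7-one | CC(C)(C)[Si](C)(C)OC/C=C(/C)CCC1=C(C)C(=O)[C@@H](O[Si](CC)(CC)CC)[C@H]2C(C)(C)CCC[C@]12C | intermediate
33 | (5S,6S,10S)-6β,15-dihydroxylabda-8,13(Z)-dien-7-one | OC/C=C(/C)CCC1=C(C)C(=O)[C@@H](O)[C@H]2C(C)(C)CCC[C@]12C | intermediate
34 | (5S,6S,7S,10S)-labda-8,13(Z)-diene-6β,7α,15-triol | OC/C=C(/C)CCC1=C(C)[C@H](O)[C@@H](O)[C@H]2C(C)(C)CCC[C@]12C | intermediate
35 | (5S,6S,7S,10S)-6β-hydroxylabda-8,13(Z)-diene-7α,15-diyl diacetate | CC(=O)OC/C=C(/C)CCC1=C(C)[C@H](OC(C)=O)[C@@H](O)[C@H]2C(C)(C)CCC[C@]12C | target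

## Step count and least certain steps

Total step count: 22 (13 steps to enone 21, 4 steps to side chain 28, 5 steps after the coupling). Longest linear sequence: 18 steps (steps 1 to 13 and 18 to 22).

**Step 7 (key step).** Two things are most likely to go wrong. Methylene transfer to an alkene flanked by two fully substituted carbons may be slow. The zinc iodide that accumulates may also ionise the allylic dimethyl ketal, which would lead to loss of methanol and aromatisation. Fallback, from 9 back to 11: dibromocarbene generated under basic phase-transfer conditions (CHBr3, 50% NaOH, BnEt3NCl), where ketals are safe, should add to the electron-rich alkene to give (5S,6R,10R)-20,20-dibromo-9,9-dimethoxy-4,4-dimethyl-5β,10β-methanodecalin-6β-ol F1. Both C–Br bonds are then reduced with Bu3SnH and a radical initiator to return 11. Facial control in this variant rests on association of the carbene precursor with the hydroxyl, which is weaker than zinc delivery.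

**Step 4.** Hydrolysis of the wrong ketal, or of both, is the risk, since the steric argument for the C6 ketal has only analogy behind it. Fallback, from 2 back to 7, with the two oxygens differentiated from the start. 4-Methoxyphenol F2 is silylated to (4-methoxyphenoxy)triisopropylsilane F3. Because the bulky silyl ether does not direct, lithiation with n-BuLi/TMEDA occurs ortho to the methoxy group, and alkylation with 2 gives [4-methoxy-3-(4-methylpent-3-en-1-yl)phenoxy]triisopropylsilane F4. n-Bu4NF releases 4-methoxy-3-(4-methylpent-3-en-1-yl)phenol F5. Acid (MeSO3H) then closes the ring at the only free position ortho to the chain, giving 4-methoxy-8,8-dimethyl-5,6,7,8-tetrahydronaphthalen-1-ol F6. Oxidation of F6 with PhI(OAc)2 in methanol places the carbonyl at the phenol carbon and the ketal at the methoxy carbon, which is 7 without ambiguity.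

**Step 18.** The Grignard reagent 29 may decay by cyclisation onto the alkene with loss of silyloxide, and addition of a long chain to the doubly flanked C9 carbonyl may be slow enough for enolisation to compete. Fallback, from 21 back to 31, with the chain joined at C12–C13 instead. CH2=CHMgBr with CeCl3 adds the small vinyl group to 21 to give 6β-(triethylsilyloxy)-9-vinyl-4,4,8,10-tetramethyl-Δ7-octalin-9-ol F7. (Z)-3-Iodobut-2-en-1-ol F8, taken as purchasable, is silylated to (Z)-tert-butyl[(3-iodobut-2-en-1-yl)oxy]dimethylsilane F9. Hydroboration of the vinyl group of F7 with 9-borabicyclo[3.3.1]nonane gives the B-alkyl borane F10. Suzuki–Miyaura coupling of F10 with F9 (PdCl2(dppf), Cs2CO3) forms the C12–C13 bond with retention of the Z geometry and gives 31.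

**Step 19.** Formation of the chromate ester at the hindered tertiary carbinol may be slow, which would let dehydration or oxidative attack on the side-chain alkene compete. Fallback, from 31 back to 32: catalytic Ph3SiOReO3 isomerises the tertiary allylic alcohol without oxidation to the secondary allylic alcohol 6β-(triethylsilyloxy)-15-(tert-butyldimethylsilyloxy)labda-8,13(Z)-dien-7-ol F11, driven by formation of the tetrasubstituted alkene. Buffered periodinane oxidation of F11 then gives 32.

**Step 21.** Hydride delivery may not be fully intramolecular, or the α-hydroxy enone may epimerise at C6 through its enediol before reduction; either would erode the trans relationship. Fallback, from 32 back to 35, with C7 set by inversion instead of by delivery. Reduction of 32 under Luche conditions (NaBH4, CeCl3·7H2O) should occur anti to the axial 6β-silyloxy group and give the 7β-alcohol 6β-(triethylsilyloxy)-15-(tert-butyldimethylsilyloxy)labda-8,13(Z)-dien-7β-ol F12. Mitsunobu reaction of F12 with acetic acid (PPh3, diisopropyl azodicarboxylate) inverts C7 to the 7α-acetate F13. HF·pyridine removes both silyl groups to give 6β,15-dihydroxylabda-8,13(Z)-dien-7α-yl acetate F14, and one equivalent of Ac2O in pyridine acetylates the primary hydroxyl of F14 to give 35.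

## Further compounds

F1 | step 7 | (5S,6R,10R)-20,20-dibromo-9,9-dimethoxy-4,4-dimethyl-5β,10β-methanodecalin-6β-ol | O[C@@H]1CCC(OC)(OC)[C@]23C(Br)(Br)[C@]12C(C)(C)CCC3
F2 | step 4 | 4-methoxyphenol | COc1ccc(O)cc1
F3 | step 4 | (4-methoxyphenoxy)triisopropylsilane | COc1ccc(O[Si](C(C)C)(C(C)C)C(C)C)cc1
F4 | step 4 | [4-methoxy-3-(4-methylpent-3-en-1-yl)phenoxy]triisopropylsilane | COc1ccc(O[Si](C(C)C)(C(C)C)C(C)C)cc1CCC=C(C)C
F5 | step 4 | 4-methoxy-3-(4-methylpent-3-en-1-yl)phenol | COc1ccc(O)cc1CCC=C(C)C
F6 | step 4 | 4-methoxy-8,8-dimethyl-5,6,7,8-tetrahydronaphthalen-1-ol | COc1ccc(O)c2c1CCCC2(C)C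
F7 | step 18 | 6β-(triethylsilyloxy)-9-vinyl-4,4,8,10-tetramethyl-Δ7-octalin-9-ol (C9 epimers) | C=CC1(O)C(C)=C[C@@H](O[Si](CC)(CC)CC)[C@H]2C(C)(C)CCC[C@]12C
F8 | step 18 | (Z)-3-iodobut-2-en-1-ol | OC/C=C(/C)I
F9 | step 18 | (Z)-tert-butyl[(3-iodobut-2-en-1-yl)oxy]dimethylsilane | CC(C)(C)[Si](C)(C)OC/C=C(/C)I
F10 | step 18 | B-alkyl-9-borabicyclo[3.3.1]nonane from F7 (boron on C12) | OC1(CCB2C3CCCC2CCC3)C(C)=C[C@@H](O[Si](CC)(CC)CC)[C@H]2C(C)(C)CCC[C@]12C
F11 | step 19 | 6β-(triethylsilyloxy)-15-(tert-butyldimethylsilyloxy)labda-8,13(Z)-dien-7-ol (C7 epimers) | CC(C)(C)[Si](C)(C)OC/C=C(/C)CCC1=C(C)C(O)[C@@H](O[Si](CC)(CC)CC)[C@H]2C(C)(C)CCC[C@]12C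
F12 | step 21 | 6β-(triethylsilyloxy)-15-(tert-butyldimethylsilyloxy)labda-8,13(Z)-dien-7β-ol | CC(C)(C)[Si](C)(C)OC/C=C(/C)CCC1=C(C)[C@@H](O)[C@@H](O[Si](CC)(CC)CC)[C@H]2C(C)(C)CCC[C@]12C
F13 | step 21 | 6β-(triethylsilyloxy)-15-(tert-butyldimethylsilyloxy)labda-8,13(Z)-dien-7α-yl acetate | CC(C)(C)[Si](C)(C)OC/C=C(/C)CCC1=C(C)[C@H](OC(C)=O)[C@@H](O[Si](CC)(CC)CC)[C@H]2C(C)(C)CCC[C@]12C
F14 | step 21 | 6β,15-dihydroxylabda-8,13(Z)-dien-7α-yl acetate | OC/C=C(/C)CCC1=C(C)[C@H](OC(C)=O)[C@@H](O)[C@H]2C(C)(C)CCC[C@]12C
A1 | alternative 1 | 2-methylacrolein | C=C(C)C=O
A2 | alternative 1 | (E)-tert-butyldimethyl[(3-methylpenta-2,4-dien-1-yl)oxy]silane | C=C/C(C)=C/CO[Si](C)(C)C(C)(C)C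
A3 | alternative 1 | 2-(tert-butyldimethylsilyloxymethyl)-1,3-dimethylcyclohex-3-ene-1-carbaldehyde (C5–H α, C10 methyl β) | O=C[C@@]1(C)CCC=C(C)[C@@H]1CO[Si](C)(C)C(C)(C)C
A4 | alternative 2 | 6α-nitro-3β-(4-methoxybenzyloxy)labda-8,13(Z)-dien-15-yl acetate | CC(=O)OC/C=C(/C)CCC1=C(C)C[C@H]([N+](=O)[O-])[C@H]2C(C)(C)[C@@H](OCc3ccc(OC)cc3)CC[C@]12C
A5 | alternative 3 | 7-O-methoxymethyl 15-O-tert-butyldimethylsilyl labda-8,13(Z)-diene-6β,7α,15-triol | CC(C)(C)[Si](C)(C)OC/C=C(/C)CCC1=C(C)[C@H](OCOC)[C@@H](O)[C@H]2C(C)(C)CCC[C@]12C
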